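**Plan**

- Retrosynthesis: the two sulfate esters and seven O-benzyl groups come off first. In each outer ring (A and C; C1 = sulfated carbon, C2 = carbon bonded to ring B, numbering on round the ring) the bonds C1–C6 and C4–C5 are then cut, leaving a ring B bis(diene) and two C5–C6 units. Last, the two aryl–C bonds from ring B to the diene arms are cut.
- Enabling feature: each outer ring carries oxygen on C1, C3 and C5 and ring B on C2. C1–C4 therefore map onto a 2-aryl-1,1,3-trioxygenated butadiene (Brassard-type ketene acetal) and C5–C6 onto an oxygenated two-carbon dienophile. Only the ketene acetal carbon emerges as a free phenol, which singles out the oxygen to be sulfated.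
- Forward order: ring B is bought as 1,3,5-tris(benzyloxy)benzene. Both acetoacetate arms are attached by rhodium carbenoid C–H functionalisation and converted into the bis(diene). Rings A and C then form together by a twofold Diels–Alder/aromatisation; sulfation and hydrogenolysis finish.
- Dienophile: an (E)-β-benzyloxyvinyl sulfoxide is used, not the sulfone. A sulfoxide leaves by thermal syn-elimination with H-5, whereas an α-sulfonyl carbanion would expel the C5 benzyloxy group by E1cB and keep the sulfur on the ring.
- Stereochemistry: the target has no stereocentre and its two biaryl axes carry no descriptor. The stereocentres of the cycloadducts are transient and are erased on aromatisation.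

Key step: step 7

Assumption: the target is drawn as the free bis(hydrogen sulfate); the sulfate monoesters are carried as triethylammonium salts and the acid form is liberated by cold cation exchange in the last operation.
Assumption: the geometry of the two ketene acetal double bonds of 6 is not controlled and is irrelevant, because these carbons become aromatic in step 7; the SMILES of 6 carries no descriptor there.

**Route**

Step 1
Reactants: 1 methyl acetoacetate
Product: 2 methyl 2-diazo-3-oxobutanoate
Conditions: 4-acetamidobenzenesulfonyl azide (p-ABSA), Et3N, MeCN, 0 °C → rt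
Reagents that add atoms: 4-acetamidobenzenesulfonyl azide, CC(=O)Nc1ccc(cc1)S(=O)(=O)N=[N+]=[N-]
Why: Regitz diazo transfer, in which the amine-generated enolate of the β-keto ester attacks the terminal nitrogen of the sulfonyl azide and the adduct collapses to the diazo compound and the sulfonamide.

Step 2
Reactants: 3 1,3,5-tris(benzyloxy)benzene; 2 methyl 2-diazo-3-oxobutanoate (about 2.5 equiv)
Product: 4 dimethyl 2,2'-[2,4,6-tris(benzyloxy)-1,3-phenylene]bis(3-oxobutanoate)
Conditions: Rh2(OAc)4 (2 mol %), 1,2-dichloroethane, 70 °C, 2 added by syringe pump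
Reagents that add atoms: none
Why: Rhodium carbenoid aromatic C–H functionalisation (formal C–H insertion by electrophilic aromatic substitution), in which the acceptor/acceptor carbenoid is attacked by the very electron-rich trialkoxybenzene and proton transfer gives the aryl acetoacetate; the first arm does not deactivate the ring, so a second carbenoid should substitute one of the two remaining equivalent positions, and stoichiometry together with growing crowding should stop the reaction at the bis-adduct.

Step 3
Reactants: 4 dimethyl 2,2'-[2,4,6-tris(benzyloxy)-1,3-phenylene]bis(3-oxobutanoate)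
Product: 5 dimethyl (2E,2'E)-2,2'-[2,4,6-tris(benzyloxy)-1,3-phenylene]bis[3-(benzyloxy)but-2-enoate]
Conditions: BnBr, Cs2CO3, DMF, 0 °C → rt
Reagents that add atoms: benzyl bromide, BrCc1ccccc1
Why: O-alkylation of a β-keto ester enolate (Williamson-type enol ether synthesis), favoured over C-alkylation because the dissociated cesium enolate in DMF reacts at oxygen and C-benzylation would build a quaternary carbon next to the 2,6-dialkoxyaryl group; the E enol ether (methyl syn to the ester) is expected, and its geometry is erased in step 4.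

Step 4
Reactants: 5 dimethyl (2E,2'E)-2,2'-[2,4,6-tris(benzyloxy)-1,3-phenylene]bis[3-(benzyloxy)but-2-enoate]
Product: 6 1,3,5-tris(benzyloxy)-2,4-bis[3-(benzyloxy)-1-methoxy-1-(trimethylsilyloxy)buta-1,3-dien-2-yl]benzene
Conditions: LDA (2.4 equiv), THF, −78 °C; Me3SiCl, −78 °C → rt; hexane, filtration under argon, used crude
Reagents that add atoms: chlorotrimethylsilane, C[Si](C)(C)Cl
Why: Standard preparation of a Brassard-type mixed vinylketene acetal, in which LDA removes a γ-proton of each β-alkoxy enoate arm and the dienolate is trapped on oxygen by Me3SiCl.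

Step 5
Reactants: 7 benzyl vinyl ether
Product: 9 benzyl 2-(phenylthio)vinyl ether (E/Z mixture), via α-chloro ether 8 (not isolated)
Conditions: PhSCl (from PhSSPh, SO2Cl2, CH2Cl2, 0 °C), CH2Cl2, −78 °C; then DBU, −78 °C → rt
Reagents that add atoms: benzenesulfenyl chloride, ClSc1ccccc1
Why: Electrophilic sulfenylation of an enol ether followed by dehydrochlorination, in which PhSCl adds through the episulfonium ion with chloride on the oxygen-bearing carbon and DBU then removes HCl from the α-chloro ether to give the β-thio enol ether.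

Step 6
Reactants: 9 benzyl 2-(phenylthio)vinyl ether (E/Z mixture)
Product: 10 (E)-2-(benzyloxy)vinyl phenyl sulfoxide (racemic at sulfur)
Conditions: mCPBA (1.0 equiv), CH2Cl2, −78 °C; then NaOBn (5 mol %), THF, rt; chromatography
Reagents that add atoms: 3-chloroperoxybenzoic acid, O=C(OO)c1cccc(Cl)c1
Why: Chemoselective sulfide-to-sulfoxide oxidation with one equivalent of peracid at low temperature (sulfur is oxidised far faster than the enol ether alkene), followed by alkoxide-catalysed addition–elimination equilibration of the push–pull alkene to the more stable E isomer, which is the geometry step 7 requires.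

Step 7
Reactants: 6 1,3,5-tris(benzyloxy)-2,4-bis[3-(benzyloxy)-1-methoxy-1-(trimethylsilyloxy)buta-1,3-dien-2-yl]benzene; 10 (E)-2-(benzyloxy)vinyl phenyl sulfoxide (3 equiv)
Product: 13 2',4,4',4'',6,6',6''-heptakis(benzyloxy)-[1,1':3',1''-terphenyl]-2,2''-diol, via bis-cycloadduct 11 (not isolated), via bis(cyclohexadienyl ketal) 12 (not isolated)
Conditions: N,O-bis(trimethylsilyl)acetamide (BSA, 4 equiv), PhMe (0.5 M), 110 °C, sealed tube; then 1 M HCl, THF, 0 °C → rt
Reagents that add atoms: none
Why: Proposed new method: each 2-aryl-3-benzyloxy-1-methoxy-1-silyloxybutadiene arm should add the β-benzyloxyvinyl sulfoxide in a concerted but asynchronous normal-demand Diels–Alder reaction, the nucleophilic CH2 terminus (C4) bonding first to the benzyloxy-bearing β-carbon of the acceptor (C5) and the ketene acetal carbon (C1) to the sulfinyl-bearing carbon (C6); the closest known reactions are the cycloaddition/aromatisation of Brassard-type mixed vinylketene acetals with activated alkenes and the use of aryl vinyl sulfoxides as acetylene equivalents that lose ArSOH after cycloaddition. Rings A and C are each closed by one intermolecular [4+2] event that forms both ring bonds (C4–C5 leading, C1–C6 following) of a six-membered carbocycle, independently on the two arms. Suprafacial addition of the E alkene places OBn and S(O)Ph trans in 11, so H-5 is cis to the sulfinyl group and is the only β-hydrogen (C1 carries none); thermal syn-elimination therefore removes PhSOH across C5–C6 and keeps the C5 oxygen, giving 12. Acid work-up collapses the methyl silyl ketal of 12 to a cross-conjugated dienone that tautomerises to the phenol, so C1 emerges as the only free hydroxyl of each outer ring. The stereocentres at C5, C6, the ketal carbon and sulfur are transient; only the trans C5/C6 relationship is controlled (by the alkene geometry), and all vanish on aromatisation. The step needs regioselectivity, secured by the matched polarisation of the donor-substituted diene terminus and the acceptor β-carbon, and enough dienophile reactivity, helped by high concentration, excess sulfoxide and BSA, which silylates the sulfenic acid before it can protodesilylate the second diene arm.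

Step 8
Reactants: 13 2',4,4',4'',6,6',6''-heptakis(benzyloxy)-[1,1':3',1''-terphenyl]-2,2''-diol
Product: 14 bis(triethylammonium) 2',4,4',4'',6,6',6''-heptakis(benzyloxy)-[1,1':3',1''-terphenyl]-2,2''-diyl bis(sulfate)
Conditions: SO3·NMe3 (6 equiv), Et3N, MeCN, 60 °C
Reagents that add atoms: sulfur trioxide–trimethylamine complex, C[N+](C)(C)S(=O)(=O)[O-]; triethylamine, CCN(CC)CC
Why: Phenol O-sulfation with a sulfur trioxide–amine complex, in which the two free phenols, the only hydroxyl groups present, take up SO3 and the sulfate monoesters are held as stable triethylammonium salts.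

Step 9
Reactants: 14 bis(triethylammonium) 2',4,4',4'',6,6',6''-heptakis(benzyloxy)-[1,1':3',1''-terphenyl]-2,2''-diyl bis(sulfate)
Product: 16 2',4,4',4'',6,6',6''-heptahydroxy-[1,1':3',1''-terphenyl]-2,2''-diyl bis(hydrogen sulfate) (target), via debenzylated bis(triethylammonium) salt 15 (not isolated)
Conditions: H2 (1 atm), 10% Pd/C, MeOH–THF, rt; filtration; Dowex 50W (H+ form), H2O, 0 °C; freeze-drying
Reagents that add atoms: none
Why: Global hydrogenolysis of the seven benzyl aryl ethers over Pd/C, to which aryl sulfate monoester salts are inert under neutral conditions, followed by cold cation exchange to give the free acid form of the target.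

**Compound list**

1 | methyl acetoacetate | COC(=O)CC(C)=O | starting material
2 | methyl 2-diazo-3-oxobutanoate | COC(=O)C(=[N+]=[N-])C(C)=O | intermediate
3 | 1,3,5-tris(benzyloxy)benzene | c1c(OCc2ccccc2)cc(OCc2ccccc2)cc1OCc1ccccc1 | starting material
4 | dimethyl 2,2'-[2,4,6-tris(benzyloxy)-1,3-phenylene]bis(3-oxobutanoate) (keto/enol tautomers; the two α-carbons are epimerisable and carried as a mixture) | COC(=O)C(C(C)=O)c1c(OCc2ccccc2)cc(OCc2ccccc2)c(C(C(C)=O)C(=O)OC)c1OCc1ccccc1 | intermediate
5 | dimethyl (2E,2'E)-2,2'-[2,4,6-tris(benzyloxy)-1,3-phenylene]bis[3-(benzyloxy)but-2-enoate] | COC(=O)/C(=C(\C)OCc1ccccc1)c1c(OCc2ccccc2)cc(OCc2ccccc2)c(/C(C(=O)OC)=C(/C)OCc2ccccc2)c1OCc1ccccc1 | intermediate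
6 | 1,3,5-tris(benzyloxy)-2,4-bis[3-(benzyloxy)-1-methoxy-1-(trimethylsilyloxy)buta-1,3-dien-2-yl]benzene (ketene acetal geometry not assigned) | C=C(OCc1ccccc1)C(=C(OC)O[Si](C)(C)C)c1c(OCc2ccccc2)cc(OCc2ccccc2)c(C(=C(OC)O[Si](C)(C)C)C(OCc2ccccc2)=C)c1OCc1ccccc1 | intermediate
7 | benzyl vinyl ether | C=COCc1ccccc1 | starting material
8 | benzyl 1-chloro-2-(phenylthio)ethyl ether (racemic) | ClC(CSc1ccccc1)OCc1ccccc1 | intermediate (not isolated)
9 | benzyl 2-(phenylthio)vinyl ether (E/Z mixture, E isomer drawn) | c1ccccc1CO/C=C/Sc1ccccc1 | intermediate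
10 | (E)-2-(benzyloxy)vinyl phenyl sulfoxide (racemic at sulfur) | O=S(/C=C/OCc1ccccc1)c1ccccc1 | intermediate
11 | 1,3,5-tris(benzyloxy)-2,4-bis[2,4-bis(benzyloxy)-6-methoxy-5-(phenylsulfinyl)-6-(trimethylsilyloxy)cyclohex-1-en-1-yl]benzene (4,5-trans in each new ring; mixture of diastereomers at the ketal carbons, at sulfur and between the rings; one representative drawn) | C1(=C(OCc2ccccc2)C[C@H](OCc2ccccc2)[C@@H](S(=O)c2ccccc2)C1(OC)O[Si](C)(C)C)c1c(OCc2ccccc2)cc(OCc2ccccc2)c(C2=C(OCc3ccccc3)C[C@H](OCc3ccccc3)[C@@H](S(=O)c3ccccc3)C2(OC)O[Si](C)(C)C)c1OCc1ccccc1 | intermediate (not isolated)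
12 | 1,3,5-tris(benzyloxy)-2,4-bis[2,4-bis(benzyloxy)-6-methoxy-6-(trimethylsilyloxy)cyclohexa-1,4-dien-1-yl]benzene (mixture of diastereomers at the two ketal carbons) | COC1(O[Si](C)(C)C)C=C(OCc2ccccc2)CC(OCc2ccccc2)=C1c1c(OCc2ccccc2)cc(OCc2ccccc2)c(C2=C(OCc3ccccc3)CC(OCc3ccccc3)=CC2(OC)O[Si](C)(C)C)c1OCc1ccccc1 | intermediate (not isolated)
13 | 2',4,4',4'',6,6',6''-heptakis(benzyloxy)-[1,1':3',1''-terphenyl]-2,2''-diol | Oc1cc(OCc2ccccc2)cc(OCc2ccccc2)c1-c1c(OCc2ccccc2)cc(OCc2ccccc2)c(-c2c(O)cc(OCc3ccccc3)cc2OCc2ccccc2)c1OCc1ccccc1 | intermediate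
14 | bis(triethylammonium) 2',4,4',4'',6,6',6''-heptakis(benzyloxy)-[1,1':3',1''-terphenyl]-2,2''-diyl bis(sulfate) | [O-]S(=O)(=O)Oc1cc(OCc2ccccc2)cc(OCc2ccccc2)c1-c1c(OCc2ccccc2)cc(OCc2ccccc2)c(-c2c(OS(=O)(=O)[O-])cc(OCc3ccccc3)cc2OCc2ccccc2)c1OCc1ccccc1.CC[NH+](CC)CC.CC[NH+](CC)CC | intermediate
15 | bis(triethylammonium) 2',4,4',4'',6,6',6''-heptahydroxy-[1,1':3',1''-terphenyl]-2,2''-diyl bis(sulfate) | [O-]S(=O)(=O)Oc1cc(O)cc(O)c1-c1c(O)cc(O)c(-c2c(OS(=O)(=O)[O-])cc(O)cc2O)c1O.CC[NH+](CC)CC.CC[NH+](CC)CC | intermediate (not isolated)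
16 | 2',4,4',4'',6,6',6''-heptahydroxy-[1,1':3',1''-terphenyl]-2,2''-diyl bis(hydrogen sulfate), CNP0320583.0 | O=S(=O)(O)Oc1cc(O)cc(O)c1-c1c(O)cc(O)c(-c2c(O)cc(O)cc2OS(=O)(=O)O)c1O | target

**Summary**

Total step count: 9. Longest linear sequence: 7 steps (steps 1, 2, 3, 4, 7, 8, 9 from methyl acetoacetate); the dienophile branch (steps 5 and 6) joins at step 7.

**Steps most likely to fail**

1. Step 7 (Proposed new method). The cycloaddition of a push–pull sulfoxide to a hindered ketene acetal diene may be too slow. Protodesilylation of the diene arms, or silyl transfer from the ketene acetal to the sulfoxide oxygen with Pummerer-type consumption of the dienophile, could then overtake ring formation, and the second arm may not react after the first.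
Fallback with known chemistry, setting out from 3 and returning at 13: double bromination of 3 (NBS, DMF, 0 °C) should give 2,4-dibromo-1,3,5-tris(benzyloxy)benzene F1. In parallel, commercial 3,5-bis(benzyloxy)phenol is protected as 1,3-bis(benzyloxy)-5-(methoxymethoxy)benzene F2 (MOMCl, i-Pr2NEt, CH2Cl2). F2 is lithiated between the MOM ether and a benzyloxy group by directed ortho-metalation (n-BuLi, THF, 0 °C) and quenched with B(OMe)3 to give, after mild acidic work-up, [2,4-bis(benzyloxy)-6-(methoxymethoxy)phenyl]boronic acid F3. Twofold Suzuki–Miyaura coupling of F1 with F3 (Pd(OAc)2, SPhos, K3PO4, toluene–H2O, 100 °C) should give the bis-MOM heptabenzyl terphenyl F4, and HCl in MeOH–THF removes the two MOM groups to deliver 13. This fallback accepts the crowded tetra-ortho-substituted biaryl couplings that the cycloaddition route avoids.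

2. Step 2. The second carbenoid substitution may stall, or the carbenoid may be diverted into O–H insertion with the enol of the first-formed β-keto ester or into oxonium ylide formation at a benzyl ether oxygen.
Fallback, setting out from 3 and returning at 4: diiodination of 3 (NIS, cat. CF3CO2H, MeCN) should give 2,4-diiodo-1,3,5-tris(benzyloxy)benzene F5. Negishi coupling with the Reformatsky reagent BrZnCH2CO2Me (Pd2(dba)3, XPhos, THF, 65 °C) gives dimethyl 2,2'-[2,4,6-tris(benzyloxy)-1,3-phenylene]diacetate F6. Double Claisen-type C-acetylation of F6 (LiHMDS, THF, −78 °C, then N-acetylimidazole) returns 4.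

3. Step 3. C-benzylation at the doubly activated carbon may compete with O-benzylation, or alkylation of the hindered enolate may remain incomplete.
Fallback, setting out from 4 and returning at 5: acid-catalysed enol ether formation with trimethyl orthoformate (cat. H2SO4, MeOH), which cannot alkylate carbon, should give dimethyl (2E,2'E)-2,2'-[2,4,6-tris(benzyloxy)-1,3-phenylene]bis(3-methoxybut-2-enoate) F7. Acid-catalysed transetherification of F7 with benzyl alcohol (cat. KHSO4, toluene, 110 °C, methanol distilled off) then gives 5.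

Further compounds
F1 | step 7 | 2,4-dibromo-1,3,5-tris(benzyloxy)benzene | Brc1c(OCc2ccccc2)cc(OCc2ccccc2)c(Br)c1OCc1ccccc1
F2 | step 7 | 1,3-bis(benzyloxy)-5-(methoxymethoxy)benzene | COCOc1cc(OCc2ccccc2)cc(OCc2ccccc2)c1
F3 | step 7 | [2,4-bis(benzyloxy)-6-(methoxymethoxy)phenyl]boronic acid | COCOc1cc(OCc2ccccc2)cc(OCc2ccccc2)c1B(O)O
F4 | step 7 | 2',4,4',4'',6,6',6''-heptakis(benzyloxy)-2,2''-bis(methoxymethoxy)-1,1':3',1''-terphenyl | COCOc1cc(OCc2ccccc2)cc(OCc2ccccc2)c1-c1c(OCc2ccccc2)cc(OCc2ccccc2)c(-c2c(OCOC)cc(OCc3ccccc3)cc2OCc2ccccc2)c1OCc1ccccc1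
F5 | step 2 | 2,4-diiodo-1,3,5-tris(benzyloxy)benzene | Ic1c(OCc2ccccc2)cc(OCc2ccccc2)c(I)c1OCc1ccccc1
F6 | step 2 | dimethyl 2,2'-[2,4,6-tris(benzyloxy)-1,3-phenylene]diacetate | COC(=O)Cc1c(OCc2ccccc2)cc(OCc2ccccc2)c(CC(=O)OC)c1OCc1ccccc1
F7 | step 3 | dimethyl (2E,2'E)-2,2'-[2,4,6-tris(benzyloxy)-1,3-phenylene]bis(3-methoxybut-2-enoate) | COC(=O)/C(=C(\C)OC)c1c(OCc2ccccc2)cc(OCc2ccccc2)c(/C(C(=O)OC)=C(/C)OC)c1OCc1ccccc1
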